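Readings and results come from a simulation on assumed constants, noise included.

Count every unit of starting material wherever it sits and the total stays at the charge, yet the listed forms in the noon run add up at the last reading to 21.4%, so unseen forms hold the rest.

| flask | starting material | protic impurity | remark | time |
|---|---|---|---|---|
| dawn | 0.12 M | 0.050 M | run made earlier |  |
| winter | 0.50 M | 0.050 M | run made earlier |  |
| noon | 0.25 M | 0.025 M | run made earlier |  |
| flask | 0.25 M | 0.0500 M |  | 6.0 d |

| run | time / d | side product / % | target / % | starting material / % |
|---|---|---|---|---|
| dawn | 0.833 | 3.7 | 0.8 | 3.4 |
| dawn | 1.67 | 3.2 | 0 | 2.2 |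
| dawn | 2.50 | 3.0 | 0 | 2.0 |
| dawn | 4.00 | 3.3 | 0 | 2.1 |
| winter | 0.417 | 29.3 | 12.4 | 9.2 |
| winter | 1.25 | 32.8 | 1.4 | 3.3 |
| winter | 2.50 | 33.0 | 0.1 | 2.2 |
| winter | 4.00 | 33.6 | 0.1 | 2.0 |
| noon | 0.250 | 13.0 | 20.0 | 16.9 |
| noon | 0.625 | 18.0 | 5.8 | 7.9 |
| noon | 1.67 | 18.4 | 0.8 | 3.1 |
| noon | 4.00 | 18.2 | 0.5 | 2.7 |

(readings scatter by 0.3 percentage points)

- at 6.0 d, what has stopped the reaction, if anything has (it is still moving / all of the starting material has reacted / forward and back rates have come level)
- side product at 6.0 d, in percent of the starting material charged

- in percentages every species weighs as the starting material in it: one target counts as two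
- in percentages every species weighs as the starting material in it: one side product counts as three
- the analysis behind the earlier runs scatters by 0.3 percentage points, standard deviation
- the reaction counts as stopped when no species that holds the starting material changes by six tenths of a point or more over the second half of the time

Starting material stands at 2.1% in the dawn run and 2.0% in the winter run, with different charges, which I read as a balance with an unseen form rather than exhaustion. My guess for the side product is that each protic impurity molecule removes one starting material early, as the limiting reagent of that loss. That gives the free charge, c(starting material) minus c(protic impurity): 0.200 M in this flask, a toll of 20.0% of the charge.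

The dawn and noon runs have free charges of 0.0700 M and 0.225 M, and their last side-product readings give a power of 1.46 over that stretch, which holds the 0.200 M of this flask. The winter run, with a free charge of 0.450 M, lies beyond that stretch, so I do not use it for the power. The noon curve reads 13.0% at 0.250 d, and that mean slope, carried on, meets the last reading at a knee near 0.350 d. I draw the flask alike: a steep start, a knee far earlier than 6.0 d, then a flat level of 15.3%.

The forecast says forward and back rates have come level and 12.5% of side product, pointing to “a reversible first-order-like exchange with the unseen product”.

The flask gives forward and back rates have come level and 14.7% of side product, where I reckoned 15.3%.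

    2 starting material ⇌ target (K = 7.60 L mol⁻¹, k = 0.0280 L mol⁻¹ min⁻¹)
    starting material + protic impurity → quenched substrate (k = 0.263 L mol⁻¹ min⁻¹)
    starting material + target → side product (k = 0.0132 L mol⁻¹ min⁻¹)
    starting material ⇌ dormant form (K = 25.0, k = 0.00367 min⁻¹)

In this flask half of the quenching up to 6.0 d is done by 0.206 h, far sooner than the 0.13 d half-life of starting material by the forward step to the dormant form alone, as it stands at 6.00 d. At 6.00 d quenched substrate holds 20.0%, matching the toll of 20.0%, with protic impurity at 0%. The neighbour flask with 0.085 M of protic impurity has a free charge of 0.165 M and a toll of 34.0%; it holds 34.0% of quenched substrate and 10.2% of side product, against 11.6% from the same power.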